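The tetrahydrofuran ring (spiro carbon of the bicyclo[3.1.1]heptane, its OCH2 carbon, the ring oxygen, the ketal carbon and the CH2 carbon) is made one atom short, as a spiro cyclobutanone, and enlarged by oxygen insertion. A 6-methylene bicyclo[3.1.1]heptane, built by an intramolecular vinylketene [2+2] cycloaddition that relays one catalyst-set carbinol centre to both bridgeheads, adds dichloroketene on the face away from the three-carbon bridge. The two chlorines are a temporary control element: in the Baeyer–Villiger step only the CH2 that lies syn to that bridge can migrate, so one operation decides which arm of the spiro carbon carries oxygen and delivers the γ-lactone that a zinc homoenolate converts into the spiroketal lactone.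

Key step: step 13

Remarks on the chemistry:
- Locants of the bicycle: C1 and C5 are the bridgeheads, C2 carries the exocyclic methylene, C3 the acyloxy group, C4 is CH2, C6 is the one-carbon bridge that becomes the spiro centre, C7 is the other one-carbon bridge. Syn and anti refer to the C2–C4 bridge.
- Ac* = (S)-3-(tert-butyldimethylsilyloxy)-2,2-dimethylbutanoyl.
- Assumption: in step 4 the antipode of the phosphoric acid that delivers the (S)-carbinol is used; (S)-TRIP is written by analogy with aryl and alkenyl aldehydes.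
- The reagents named under the steps and compounds 1, 5, 6 and 23 are taken as commercial.

Step 1
Reactants: 1 methyl 2,2-dimethyl-3-oxobutanoate
Product: 2 methyl (S)-3-hydroxy-2,2-dimethylbutanoate
Conditions: H2 (50 atm), RuCl2[(S)-BINAP] (0.5 mol %), MeOH, 50 °C
Reagents that add atoms: none
Why: Noyori asymmetric hydrogenation of a β-keto ester; the ester-chelated ketone is reduced on the face fixed by the (S)-BINAP ligand, which should set the (S)-carbinol of the side chain.

Step 2
Reactants: 2 methyl (S)-3-hydroxy-2,2-dimethylbutanoate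
Product: 3 methyl (S)-3-(tert-butyldimethylsilyloxy)-2,2-dimethylbutanoate
Conditions: TBSOTf, 2,6-lutidine, CH2Cl2, 0 °C
Reagents that add atoms: tert-butyldimethylsilyl triflate, CC(C)(C)[Si](C)(C)OS(=O)(=O)C(F)(F)F
Why: Silyl ether protection of a hindered secondary alcohol with a silyl triflate; no stereocentre is touched.

Step 3
Reactants: 3 methyl (S)-3-(tert-butyldimethylsilyloxy)-2,2-dimethylbutanoate
Product: 4 (S)-3-(tert-butyldimethylsilyloxy)-2,2-dimethylbutanoic acid
Conditions: LiOH·H2O, THF/MeOH/H2O, 50 °C; then 1 M HCl to pH 3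
Reagents that add atoms: lithium hydroxide, [Li+].[OH-]
Why: Saponification of the methyl ester; the α-carbon is quaternary and cannot epimerise, and the silyl ether should survive.

Step 4
Reactants: 5 ethyl (E)-3-methyl-4-oxobut-2-enoate; 6 allenylboronic acid pinacol ester
Product: 7 ethyl (S,E)-4-hydroxy-3-methylhept-2-en-6-ynoate
Conditions: (S)-TRIP [3,3'-bis(2,4,6-triisopropylphenyl)-BINOL hydrogen phosphate] (5 mol %), 4 Å MS, toluene, −20 °C
Reagents that add atoms: none
Why: Chiral-phosphoric-acid-catalysed propargylation of an aldehyde by an allenylboronate through a closed six-membered SE2' transition state; the catalyst fixes the aldehyde face and sets the (S)-carbinol, the only catalyst-set stereocentre of the core.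

Step 5
Reactants: 7 ethyl (S,E)-4-hydroxy-3-methylhept-2-en-6-ynoate; 4 (S)-3-(tert-butyldimethylsilyloxy)-2,2-dimethylbutanoic acid
Product: 8 ethyl (S,E)-4-(Ac*O)-3-methylhept-2-en-6-ynoate
Conditions: 2,4,6-trichlorobenzoyl chloride, Et3N, THF, 25 °C; then DMAP, toluene, 25 °C
Reagents that add atoms: none
Why: Yamaguchi esterification (mixed anhydride, DMAP acyl transfer) joins the hindered acid to the secondary alcohol with retention at both carbinol centres, so the final ester is in place from here on.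

Step 6
Reactants: 8 ethyl (S,E)-4-(Ac*O)-3-methylhept-2-en-6-ynoate
Product: 9 ethyl (2E,4S,6Z)-4-(Ac*O)-3-methyl-7-(phenylthio)hepta-2,6-dienoate
Conditions: PhSH (1.0 equiv), Et3B (0.2 equiv), air, toluene, −20 °C
Reagents that add atoms: thiophenol, Sc1ccccc1
Why: Radical thiol–yne hydrothiolation (anti-Markovnikov addition of the thiyl radical to the terminal alkyne carbon); kinetic hydrogen transfer without excess thiol should give mainly the Z vinyl sulfide, and any E isomer converges at step 11.

Step 7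
Reactants: 9 ethyl (2E,4S,6Z)-4-(Ac*O)-3-methyl-7-(phenylthio)hepta-2,6-dienoate
Product: 10 (2E,4S,6Z)-4-(Ac*O)-3-methyl-7-(phenylthio)hepta-2,6-dienoic acid
Conditions: LiOH·H2O, THF/H2O, 25 °C; then 1 M HCl to pH 4, 0 °C
Reagents that add atoms: lithium hydroxide, [Li+].[OH-]
Why: Saponification of the unhindered ethyl ester; the α-quaternary Ac* ester is too hindered to be cleaved under these conditions.

Step 8
Reactants: 10 (2E,4S,6Z)-4-(Ac*O)-3-methyl-7-(phenylthio)hepta-2,6-dienoic acid
Product: 13 (3S)-2-methylene-7-oxo-6-syn-(phenylthio)bicyclo[3.1.1]heptan-3-yl Ac* ester (acyloxy anti to C6), via acid chloride 11 (not isolated), via vinylketene 12 (not isolated)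
Conditions: 1-chloro-N,N,2-trimethylprop-1-en-1-amine, CH2Cl2, 0 °C; then slow addition to Et3N, toluene, 110 °C, high dilution
Reagents that add atoms: none
Why: Intramolecular [2+2] cycloaddition of a vinylketene (from γ-deprotonation of the acid chloride) with the vinyl sulfide: the ketene carbonyl carbon bonds to the sulfide β-carbon and the ketene α-carbon to the sulfur-stabilised carbon, which gives the bridged rather than the fused cyclobutanone, and the C3 acyloxy group should avoid the developing sulfur-bearing bridge, so that the C3 configuration is relayed to both bridgeheads C1 and C5 in one event.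

Step 9
Reactants: 13 (3S)-2-methylene-7-oxo-6-syn-(phenylthio)bicyclo[3.1.1]heptan-3-yl Ac* ester
Product: 15 (3S)-2-methylene-6-syn-(phenylthio)bicyclo[3.1.1]heptan-3-yl Ac* ester, via tosylhydrazone 14 (not isolated)
Conditions: TsNHNH2, EtOH, 50 °C; then catecholborane, CHCl3, 0 °C; NaOAc·3H2O, 60 °C
Reagents that add atoms: none
Why: Reductive deoxygenation of the cyclobutanone through its tosylhydrazone (hydroboration of C=N, then loss of sulfinate and dinitrogen from the diazene); the bridgeheads cannot enolise, so no stereocentre is affected and the ester and alkene are left alone.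

Step 10
Reactants: 15 (3S)-2-methylene-6-syn-(phenylthio)bicyclo[3.1.1]heptan-3-yl Ac* ester
Product: 16 (3S)-2-methylene-6-syn-(phenylsulfinyl)bicyclo[3.1.1]heptan-3-yl Ac* ester (mixture at sulfur)
Conditions: NaIO4, MeOH/H2O, 0 °C to 25 °C
Reagents that add atoms: sodium periodate, [Na+].[O-]I(=O)(=O)=O
Why: Chemoselective sulfide-to-sulfoxide oxidation with periodate, which does not touch the 1,1-disubstituted alkene.

Step 11
Reactants: 16 (3S)-2-methylene-6-syn-(phenylsulfinyl)bicyclo[3.1.1]heptan-3-yl Ac* ester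
Product: 18 (3S)-2,6-dimethylenebicyclo[3.1.1]heptan-3-yl Ac* ester, via 6-methyl sulfoxide 17 (not isolated)
Conditions: LiN(i-Pr)2, THF, −78 °C; MeI; then NaHCO3, toluene, 110 °C
Reagents that add atoms: iodomethane, CI
Why: α-Methylation of the sulfinyl carbanion followed by thermal syn-elimination of benzenesulfenic acid (sulfoxide pyrolysis); the only β-hydrogens available without forming a bridgehead alkene are those of the new methyl group, so only the exocyclic 6-methylene forms, and its CH2 is the future OCH2 carbon.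

Step 12
Reactants: 18 (3S)-2,6-dimethylenebicyclo[3.1.1]heptan-3-yl Ac* ester
Product: 19 spiro[bicyclo[3.1.1]heptane-6,1'-cyclobutane] 2',2'-dichloro-3'-ketone (CCl2 anti, CH2 syn; 2-methylene and 3-OAc* unchanged)
Conditions: Cl3CCOCl, Zn–Cu couple, POCl3, Et2O, 25 °C
Reagents that add atoms: trichloroacetyl chloride, ClC(=O)C(Cl)(Cl)Cl
Why: [2+2] cycloaddition of dichloroketene to the strained methylenecyclobutane: the ketene carbonyl carbon bonds to the CH2 terminus and the CCl2 carbon to C6 from the face anti to the C2–C4 bridge, which sets the spiro centre; the 2-methylene group, deactivated by the allylic acyloxy group and more hindered, should react more slowly.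

Step 13
Reactants: 19 spiro 2',2'-dichlorocyclobutan-3'-one
Product: 22 spiro[bicyclo[3.1.1]heptane-6,3'-oxolan]-5'-one (OCH2 syn, CH2C=O anti; 2-methylene and 3-OAc* unchanged), via perhydrate 20 (not isolated), via dichlorolactone 21 (not isolated)
Conditions: 30% H2O2, AcOH, 5 °C; then Zn dust, 20 °C
Reagents that add atoms: hydrogen peroxide, OO
Why: Hydrogen peroxide adds to the strained, doubly activated carbonyl to give the Criegee perhydrate 20; 1,2-shift of the non-halogenated CH2 to oxygen with loss of water enlarges the cyclobutanone to the γ-lactone 21, and zinc then removes both chlorines in the same acetic acid, which spares the moisture-sensitive dichlorolactone an aqueous work-up. This is a Baeyer–Villiger ring expansion of an α,α-dichlorocyclobutanone and follows the same regiochemical logic as the diazomethane and Beckmann ring enlargements of such ketones. No ring is closed: the five-membered ring arises from the four-membered one by insertion of oxygen between the carbonyl carbon and the migrating CH2. No new stereocentre is formed; the configuration of the spiro carbon from step 12 is carried through and now fixes the oxygen on the syn arm. The step needs regioselectivity (CH2 against CCl2 migration) and chemoselectivity over the 2-methylene group: the electron-poor CCl2 carbon has a negligible migratory aptitude, and nucleophilic H2O2 at 5 °C should attack the cyclobutanone much faster than peracetic acid can form and epoxidise the acyloxy-deactivated alkene.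

Step 14
Reactants: 22 spiro γ-lactone; 23 methyl (S)-3-bromo-2-methylpropanoate
Product: 25 methyl (R)-2-methyl-3-(spiro-4',5'-dihydrofuran-2'-yl)propanoate (2-methylene and 3-OAc* unchanged), via ketene acetal phosphate 24 (not isolated)
Conditions: KN(SiMe3)2, (PhO)2P(O)Cl, THF/HMPA, −78 °C; then the organozinc bromide from 23 (Zn dust, LiCl, THF, 40 °C), Pd(PPh3)4 (5 mol %), 45 °C
Reagents that add atoms: none
Why: Enolisation of the γ-lactone at its only α-CH2 and O-phosphorylation give the ketene acetal phosphate, which undergoes Negishi coupling with the zinc homoenolate; the methyl-bearing stereocentre is bought with 23 and is not at the metallated carbon, so it should be retained.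

Step 15
Reactants: 25 dihydrofuran methyl ester
Product: 27 target CNP0212779.5, via dihydrofuran acid 26 (not isolated)
Conditions: LiOH·H2O, THF/MeOH/H2O, 0 °C to 25 °C; then 48% aq. HF, MeCN, 0 °C to 25 °C
Reagents that add atoms: lithium hydroxide, [Li+].[OH-]
Why: Saponification, then acid-mediated spiroketalisation: protonation of the enol ether gives the cyclic oxocarbenium ion, the carboxylic acid closes the lactone onto it (5-exo), and HF removes the silyl ether; the spiroketal carbon equilibrates under acid and should settle with the ring oxygen pseudo-axial on the lactone (anomeric effect) and trans to the pseudo-equatorial α-methyl group, which is the configuration of the target.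

Compound list
1 | methyl 2,2-dimethyl-3-oxobutanoate | COC(=O)C(C)(C)C(C)=O | starting material
2 | methyl (S)-3-hydroxy-2,2-dimethylbutanoate | COC(=O)C(C)(C)[C@H](C)O | intermediate
3 | methyl (S)-3-(tert-butyldimethylsilyloxy)-2,2-dimethylbutanoate | COC(=O)C(C)(C)[C@H](C)O[Si](C)(C)C(C)(C)C | intermediate
4 | (S)-3-(tert-butyldimethylsilyloxy)-2,2-dimethylbutanoic acid | OC(=O)C(C)(C)[C@H](C)O[Si](C)(C)C(C)(C)C | intermediate
5 | ethyl (E)-3-methyl-4-oxobut-2-enoate | CCOC(=O)/C=C(\C)C=O | starting material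
6 | allenylboronic acid pinacol ester | C=C=CB1OC(C)(C)C(C)(C)O1 | starting material
7 | ethyl (S,E)-4-hydroxy-3-methylhept-2-en-6-ynoate | CCOC(=O)/C=C(\C)[C@@H](O)CC#C | intermediate
8 | ethyl (S,E)-4-(Ac*O)-3-methylhept-2-en-6-ynoate | CCOC(=O)/C=C(\C)[C@@H](OC(=O)C(C)(C)[C@H](C)O[Si](C)(C)C(C)(C)C)CC#C | intermediate
9 | ethyl (2E,4S,6Z)-4-(Ac*O)-3-methyl-7-(phenylthio)hepta-2,6-dienoate | CCOC(=O)/C=C(\C)[C@@H](OC(=O)C(C)(C)[C@H](C)O[Si](C)(C)C(C)(C)C)C/C=C\Sc1ccccc1 | intermediate
10 | (2E,4S,6Z)-4-(Ac*O)-3-methyl-7-(phenylthio)hepta-2,6-dienoic acid | OC(=O)/C=C(\C)[C@@H](OC(=O)C(C)(C)[C@H](C)O[Si](C)(C)C(C)(C)C)C/C=C\Sc1ccccc1 | intermediate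
11 | acid chloride of 10 | ClC(=O)/C=C(\C)[C@@H](OC(=O)C(C)(C)[C@H](C)O[Si](C)(C)C(C)(C)C)C/C=C\Sc1ccccc1 | intermediate (not isolated)
12 | vinylketene: (4S,6Z)-4-(Ac*O)-3-methylene-7-(phenylthio)hepta-1,6-dien-1-one | O=C=CC(=C)[C@@H](OC(=O)C(C)(C)[C@H](C)O[Si](C)(C)C(C)(C)C)C/C=C\Sc1ccccc1 | intermediate (not isolated)
13 | (3S)-2-methylene-7-oxo-6-syn-(phenylthio)bicyclo[3.1.1]heptan-3-yl Ac* ester, acyloxy anti to C6 | C=C1[C@@H](OC(=O)C(C)(C)[C@H](C)O[Si](C)(C)C(C)(C)C)C[C@H]2C(=O)[C@@H]1[C@H]2Sc1ccccc1 | intermediate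
14 | tosylhydrazone of 13 | C=C1[C@@H](OC(=O)C(C)(C)[C@H](C)O[Si](C)(C)C(C)(C)C)C[C@H]2C(=NNS(=O)(=O)c3ccc(C)cc3)[C@@H]1[C@H]2Sc1ccccc1 | intermediate (not isolated)
15 | (3S)-2-methylene-6-syn-(phenylthio)bicyclo[3.1.1]heptan-3-yl Ac* ester | C=C1[C@@H](OC(=O)C(C)(C)[C@H](C)O[Si](C)(C)C(C)(C)C)C[C@H]2C[C@@H]1[C@H]2Sc1ccccc1 | intermediate
16 | (3S)-2-methylene-6-syn-(phenylsulfinyl)bicyclo[3.1.1]heptan-3-yl Ac* ester, mixture at sulfur | C=C1[C@@H](OC(=O)C(C)(C)[C@H](C)O[Si](C)(C)C(C)(C)C)C[C@H]2C[C@@H]1[C@H]2S(=O)c1ccccc1 | intermediate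
17 | (3S)-6-methyl-2-methylene-6-(phenylsulfinyl)bicyclo[3.1.1]heptan-3-yl Ac* ester, mixture at C6 and sulfur | C=C1[C@@H](OC(=O)C(C)(C)[C@H](C)O[Si](C)(C)C(C)(C)C)C[C@H]2C[C@@H]1C2(C)S(=O)c1ccccc1 | intermediate (not isolated)
18 | (3S)-2,6-dimethylenebicyclo[3.1.1]heptan-3-yl Ac* ester | C=C1[C@@H](OC(=O)C(C)(C)[C@H](C)O[Si](C)(C)C(C)(C)C)C[C@H]2C[C@@H]1C2=C | intermediate
19 | spiro[bicyclo[3.1.1]heptane-6,1'-cyclobutane] 2',2'-dichloro-3'-ketone, CCl2 anti | C=C1[C@@H](OC(=O)C(C)(C)[C@H](C)O[Si](C)(C)C(C)(C)C)C[C@H]2C[C@@H]1[C@@]21CC(=O)C1(Cl)Cl | intermediate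
20 | Criegee perhydrate of 19 | C=C1[C@@H](OC(=O)C(C)(C)[C@H](C)O[Si](C)(C)C(C)(C)C)C[C@H]2C[C@@H]1[C@@]21CC(O)(OO)C1(Cl)Cl | intermediate (not isolated)
21 | spiro 4',4'-dichloro-oxolan-5'-one (dichloro-γ-lactone), OCH2 syn | C=C1[C@@H](OC(=O)C(C)(C)[C@H](C)O[Si](C)(C)C(C)(C)C)C[C@H]2C[C@@H]1[C@@]21COC(=O)C1(Cl)Cl | intermediate (not isolated)
22 | spiro[bicyclo[3.1.1]heptane-6,3'-oxolan]-5'-one (γ-lactone), OCH2 syn | C=C1[C@@H](OC(=O)C(C)(C)[C@H](C)O[Si](C)(C)C(C)(C)C)C[C@H]2C[C@@H]1[C@@]21COC(=O)C1 | intermediate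
23 | methyl (S)-3-bromo-2-methylpropanoate | BrC[C@@H](C)C(=O)OC | starting material
24 | ketene acetal diphenyl phosphate of 22 | C=C1[C@@H](OC(=O)C(C)(C)[C@H](C)O[Si](C)(C)C(C)(C)C)C[C@H]2C[C@@H]1[C@@]21COC(OP(=O)(Oc3ccccc3)Oc3ccccc3)=C1 | intermediate (not isolated)
25 | methyl (R)-2-methyl-3-(spiro-4',5'-dihydrofuran-2'-yl)propanoate | C=C1[C@@H](OC(=O)C(C)(C)[C@H](C)O[Si](C)(C)C(C)(C)C)C[C@H]2C[C@@H]1[C@@]21COC(C[C@@H](C)C(=O)OC)=C1 | intermediate
26 | (R)-2-methyl-3-(spiro-4',5'-dihydrofuran-2'-yl)propanoic acid | C=C1[C@@H](OC(=O)C(C)(C)[C@H](C)O[Si](C)(C)C(C)(C)C)C[C@H]2C[C@@H]1[C@@]21COC(C[C@@H](C)C(=O)O)=C1 | intermediate (not isolated)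
27 | CNP0212779.5: (1R,3S,5R,6S)-2-methylenebicyclo[3.1.1]heptan-3-yl (S)-3-hydroxy-2,2-dimethylbutanoate, C6 spiro-fused as C8' of a (3'R,5'R)-3'-methyl-1',6'-dioxaspiro[4.4]nonan-2'-one, OCH2 syn | C=C1[C@@H](OC(=O)C(C)(C)[C@H](C)O)C[C@H]2C[C@@H]1[C@@]21CO[C@@]2(C[C@@H](C)C(=O)O2)C1 | target

Total step count: 15. Longest linear sequence: 14 steps (steps 1–3, then 5–15; from aldehyde 5 it is 12 steps).

Steps most likely to fail

1. Step 8. The facial relay may erode, with the acyloxy group ending on the side of the sulfur-bearing bridge. Deprotonation may occur at the acyloxy-bearing CH instead of the methyl group. The E sulfide carried over from step 6 gives a weaker relay. Fallback: a ketene dithioacetal as the ketenophile, which is more nucleophilic and places sulfur on both faces of the future C6, so the relay no longer depends on alkene geometry. It sets out from 8: copper-catalysed thiolation of the terminal alkyne (CuI, PhSSPh, K2CO3, DMSO) should give the alkynyl sulfide F1. Acid-catalysed addition of thiophenol (TsOH cat., CH2Cl2) should give the ketene dithioacetal ester F2. Saponification as in step 7 gives the ketene dithioacetal acid F3. The acid chloride/Et3N cycloaddition of step 8 gives the 6,6-bis(phenylthio) ketone F4. Tosylhydrazone reduction as in step 9 gives the 6,6-bis(phenylthio) bicycle F5. One C–S bond is then removed with Bu3SnH/AIBN (1 equiv, toluene, 80 °C), and the route is rejoined at 15; both C6 epimers serve in steps 10 and 11.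

2. Step 13. Peracid formed in situ may epoxidise the 2-methylene group, the perhydrate may open by expulsion of the dichloromethyl carbon, or the silyl ether may be lost in acetic acid. Fallback: nitrogen instead of oxygen insertion, which needs no oxidant. It sets out from 19: Beckmann ring expansion with O-(mesitylsulfonyl)hydroxylamine and then basic alumina, in which the non-chlorinated CH2 migrates, should give the dichloro-γ-lactam F6. Zn/AcOH gives the γ-lactam F7. N-Nitrosation (NaNO2, Ac2O/AcOH, 0 °C) gives the N-nitroso lactam F8. Warming F8 in toluene should cause rearrangement with loss of dinitrogen to the γ-lactone, and the route is rejoined at 22.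

3. Step 14. The five-membered ketene acetal phosphate may decompose (hydrolysis, C-phosphorylation), or the sp3 zinc reagent may transmetallate slowly and undergo β-hydride elimination. Fallback: acyl substitution instead of enol phosphate coupling. It sets out from 22: AlMe3/EtSH (CH2Cl2, 0 °C) opens the lactone to the hydroxy thioester F9, which is silylated at once (TESOTf, 2,6-lutidine) to the silyl ether thioester F10. Fukuyama coupling with the organozinc bromide from 23 (PdCl2(PPh3)2, THF/toluene) should give the keto ester F11. LiOH and then aqueous HF/MeCN, as in step 15, remove both silyl groups and close hemiketal and lactone, so the route is rejoined at 27.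

Further compounds
F1 | step 8 | ethyl (S,E)-4-(Ac*O)-3-methyl-7-(phenylthio)hept-2-en-6-ynoate | CCOC(=O)/C=C(\C)[C@@H](OC(=O)C(C)(C)[C@H](C)O[Si](C)(C)C(C)(C)C)CC#CSc1ccccc1
F2 | step 8 | ethyl (S,E)-4-(Ac*O)-3-methyl-7,7-bis(phenylthio)hepta-2,6-dienoate | CCOC(=O)/C=C(\C)[C@@H](OC(=O)C(C)(C)[C@H](C)O[Si](C)(C)C(C)(C)C)CC=C(Sc1ccccc1)Sc1ccccc1
F3 | step 8 | (S,E)-4-(Ac*O)-3-methyl-7,7-bis(phenylthio)hepta-2,6-dienoic acid | OC(=O)/C=C(\C)[C@@H](OC(=O)C(C)(C)[C@H](C)O[Si](C)(C)C(C)(C)C)CC=C(Sc1ccccc1)Sc1ccccc1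
F4 | step 8 | (3S)-2-methylene-7-oxo-6,6-bis(phenylthio)bicyclo[3.1.1]heptan-3-yl Ac* ester | C=C1[C@@H](OC(=O)C(C)(C)[C@H](C)O[Si](C)(C)C(C)(C)C)C[C@H]2C(=O)[C@@H]1C2(Sc1ccccc1)Sc1ccccc1
F5 | step 8 | (3S)-2-methylene-6,6-bis(phenylthio)bicyclo[3.1.1]heptan-3-yl Ac* ester | C=C1[C@@H](OC(=O)C(C)(C)[C@H](C)O[Si](C)(C)C(C)(C)C)C[C@H]2C[C@@H]1C2(Sc1ccccc1)Sc1ccccc1
F6 | step 13 | spiro 4',4'-dichloropyrrolidin-5'-one (dichloro-γ-lactam), NCH2 syn | C=C1[C@@H](OC(=O)C(C)(C)[C@H](C)O[Si](C)(C)C(C)(C)C)C[C@H]2C[C@@H]1[C@@]21CNC(=O)C1(Cl)Cl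
F7 | step 13 | spiro pyrrolidin-5'-one (γ-lactam), NCH2 syn | C=C1[C@@H](OC(=O)C(C)(C)[C@H](C)O[Si](C)(C)C(C)(C)C)C[C@H]2C[C@@H]1[C@@]21CNC(=O)C1
F8 | step 13 | N-nitroso derivative of the γ-lactam | C=C1[C@@H](OC(=O)C(C)(C)[C@H](C)O[Si](C)(C)C(C)(C)C)C[C@H]2C[C@@H]1[C@@]21CN(N=O)C(=O)C1
F9 | step 14 | S-ethyl 2-[6-syn-(hydroxymethyl)bicyclo[3.1.1]heptan-6-yl]ethanethioate (2-methylene and 3-OAc* unchanged) | C=C1[C@@H](OC(=O)C(C)(C)[C@H](C)O[Si](C)(C)C(C)(C)C)C[C@H]2C[C@@H]1[C@]2(CO)CC(=O)SCC
F10 | step 14 | triethylsilyl ether of the hydroxy thioester | C=C1[C@@H](OC(=O)C(C)(C)[C@H](C)O[Si](C)(C)C(C)(C)C)C[C@H]2C[C@@H]1[C@]2(CO[Si](CC)(CC)CC)CC(=O)SCC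
F11 | step 14 | methyl (R)-2-methyl-4-oxo-5-[6-syn-(triethylsilyloxymethyl)bicyclo[3.1.1]heptan-6-yl]pentanoate (2-methylene and 3-OAc* unchanged) | C=C1[C@@H](OC(=O)C(C)(C)[C@H](C)O[Si](C)(C)C(C)(C)C)C[C@H]2C[C@@H]1[C@]2(CO[Si](CC)(CC)CC)CC(=O)C[C@@H](C)C(=O)OC
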